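**Plan**
- Retrosynthesis cuts the bond between the bridging CH2 and the filicinic ring, then the C8–acetyl and C6–CHO bonds of the chromene, then the pyran bonds C4–C4a, O1–C8a and O1–C2, and, in the other half, the two C–CH3 bonds at the quaternary ring carbon.
- Enabling feature: the arene bond C4a–C8a carries pyran carbon C4 and oxygen O1 side by side (an aryne retron), with an oxygen-bearing C5 beside C4a to steer the addition and a CH at C8 beside C8a.
- Forward: phloroglucinol is taken in four steps to an ortho-silyl aryl triflate; its aryne inserts into the C=O bond of prenal and closes the pyran ring (step 5).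
- C6 is then formylated and C8 acetylated by two directed metalations, the MOM ethers are removed, and the aldehyde is joined reductively to propionylfilicinic acid, made in one step from flopropione.
- Stereochemistry: the target has no stereocentre and no stereogenic double bond, so nothing has to be controlled.

Key step: step 5

Assumption: the target is drawn as one enol tautomer of the acylfilicinic ring; the tautomers interconvert, and the route aims at this constitution.

**Route**

Step 1
Reactants: 1 phloroglucinol
Product: 2 3,5-bis(methoxymethoxy)phenol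
Conditions: NaH (2.1 equiv), MOMCl (2.0 equiv), DMF, 0 °C → rt; chromatography
Reagents that add atoms: chloromethyl methyl ether (MOMCl), COCCl
Why: Williamson-type O-alkylation of the sodium phenoxides (MOM protection); the three hydroxyls are equivalent, so two equivalents of base and reagent should make the bis-ether the main fraction, separable from mono- and tris-ethers.

Step 2
Reactants: 2 3,5-bis(methoxymethoxy)phenol
Product: 3 3,5-bis(methoxymethoxy)phenyl N-isopropylcarbamate
Conditions: i-PrNCO, Et3N (cat.), CH2Cl2, rt
Reagents that add atoms: isopropyl isocyanate, CC(C)N=C=O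
Why: amine-catalysed addition of the phenol to the isocyanate (carbamoylation) installs a group that is both the strongest ortho director on the ring and cleavable later by mild base.

Step 3
Reactants: 3 3,5-bis(methoxymethoxy)phenyl N-isopropylcarbamate
Product: 7 3,5-bis(methoxymethoxy)-2-(trimethylsilyl)phenyl N-isopropylcarbamate, via N-silyl carbamate 4 (not isolated), via aryllithium 5 (not isolated), via N,C-disilyl carbamate 6 (not isolated)
Conditions: TBSOTf, TMEDA, Et2O, 0 °C → rt; n-BuLi, TMEDA, −78 °C; Me3SiCl, −78 °C → rt; cold 5% aq. NaHSO4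
Reagents that add atoms: chlorotrimethylsilane, C[Si](C)(C)Cl; tert-butyldimethylsilyl triflate, CC(C)(C)[Si](C)(C)OS(=O)(=O)C(F)(F)F (its silyl group is carried only by intermediates 4 to 6)
Why: directed ortho-metalation with transient N-silylation of the N–H: n-BuLi/TMEDA should remove the C2 proton, flanked by the carbamate oxygen and a MOM ether, in preference to C4 between the two weaker MOM directors; Me3SiCl traps the aryllithium and the N–Si bond is hydrolysed on work-up.

Step 4
Reactants: 7 3,5-bis(methoxymethoxy)-2-(trimethylsilyl)phenyl N-isopropylcarbamate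
Product: 9 3,5-bis(methoxymethoxy)-2-(trimethylsilyl)phenyl trifluoromethanesulfonate, via silyl phenol 8 (not isolated)
Conditions: DBU, Et2NH, MeCN, 40 °C; then PhNTf2, rt
Reagents that add atoms: N-phenylbis(trifluoromethanesulfonimide), O=S(=O)(N(c1ccccc1)S(=O)(=O)C(F)(F)F)C(F)(F)F
Why: one-pot carbamate-to-triflate exchange: DBU deprotonates the N–H, E1cB loss of isopropyl isocyanate (trapped by Et2NH as a urea) frees the phenoxide, and PhNTf2 sulfonylates it in situ; MOM ethers and the aryl–silicon bond tolerate these mildly basic conditions.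

Step 5
Reactants: 9 3,5-bis(methoxymethoxy)-2-(trimethylsilyl)phenyl trifluoromethanesulfonate; 10 3-methylbut-2-enal (prenal)
Product: 14 5,7-bis(methoxymethoxy)-2,2-dimethyl-2H-chromene, via 3,5-bis(methoxymethoxy)benzyne 11 (not isolated), via benzoxete 12 (not isolated), via vinyl ortho-quinone methide 13 (not isolated)
Conditions: CsF (3 equiv), prenal (5 equiv), MeCN, 50 °C, slow addition of 9
Reagents that add atoms: none
Why: Fluoride attacks silicon and triflate leaves (1,2-elimination) to give aryne 11; the carbonyl oxygen of prenal adds to the aryne carbon remote from the adjacent MOM ether and the aryl anion closes on the carbonyl carbon, a formal [2+2] that forms O1–C8a and C4–C4a in benzoxete 12. Thermal 4π opening of 12 gives the vinyl ortho-quinone methide 13, and disrotatory oxa-6π electrocyclisation of its (Z)-isomer closes the six-membered pyran through O1–C2 and restores aromaticity. The closest known reaction type is the fluoride-mediated insertion of arynes into the C=O bond of α,β-unsaturated aldehydes to give 2H-chromenes. No stereocentre remains in 14, since the one in 12 is lost on ring opening. The step needs regioselective addition to the unsymmetrical aryne; the MOM-oxy group next to the triple bond secures it by inductive withdrawal, making the remote aryne carbon electrophilic and stabilising the developing anion beside it, so oxygen ends on C8a and carbon on C4a (5,7- and not 6,8-dioxygenation). Excess prenal, slow release of the aryne and the fast intramolecular 6π closure should favour C=O addition over ene reaction or capture of 13 by a second aryne.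

Step 6
Reactants: 14 5,7-bis(methoxymethoxy)-2,2-dimethyl-2H-chromene
Product: 17 5,7-bis(methoxymethoxy)-2,2-dimethyl-2H-chromene-6-carbaldehyde, via C6 aryllithium 15 (not isolated), via hemiaminal alkoxide 16 (not isolated)
Conditions: n-BuLi, THF, 0 °C; DMF, 0 °C → rt; H2O
Reagents that add atoms: N,N-dimethylformamide, CN(C)C=O
Why: directed ortho-metalation followed by formylation with DMF: C6–H lies between two MOM ethers whose chelating side chains cooperate, whereas C8–H has one MOM neighbour and the weakly coordinating tertiary-alkyl ring oxygen, so lithiation should occur at C6.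

Step 7
Reactants: 17 5,7-bis(methoxymethoxy)-2,2-dimethyl-2H-chromene-6-carbaldehyde
Product: 21 8-acetyl-5,7-bis(methoxymethoxy)-2,2-dimethyl-2H-chromene-6-carbaldehyde, via amino alkoxide 18 (not isolated), via C8 aryllithium 19 (not isolated), via tetrahedral acetamide adduct 20 (not isolated)
Conditions: lithium 4-methylpiperazin-1-ide (from 1-methylpiperazine + n-BuLi), THF, −20 °C; n-BuLi, TMEDA, −20 °C; MeC(O)N(OMe)Me, −78 → 0 °C; H2O
Reagents that add atoms: N-methoxy-N-methylacetamide, CC(=O)N(C)OC; 1-methylpiperazine, CN1CCNCC1 (carried only by intermediates 18 to 20)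
Why: in situ α-amino alkoxide protection of the aldehyde followed by directed ortho-metalation: the masked formyl group is inert to n-BuLi, the only remaining arene C–H (C8, between the C7 MOM ether and O1) is lithiated, the Weinreb amide transfers acetyl through a stable chelate without over-addition, and water releases both carbonyl groups.

Step 8
Reactants: 21 8-acetyl-5,7-bis(methoxymethoxy)-2,2-dimethyl-2H-chromene-6-carbaldehyde
Product: 22 8-acetyl-5,7-dihydroxy-2,2-dimethyl-2H-chromene-6-carbaldehyde
Conditions: HCl (1.25 M in MeOH), 40 °C; aqueous work-up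
Reagents that add atoms: none
Why: acid-catalysed acetal exchange in methanol (MOM cleavage) frees both phenols; the two acyl groups lower the electron density of the arene and should protect the chromene double bond from protonation.

Step 9
Reactants: 23 flopropione (2,4,6-trihydroxypropiophenone)
Product: 24 3,5-dihydroxy-4,4-dimethyl-2-propanoylcyclohexa-2,5-dien-1-one (propionylfilicinic acid)
Conditions: NaOMe (4 equiv), MeI (2.2 equiv), MeOH, 0 °C → rt; aq. HCl work-up
Reagents that add atoms: iodomethane, CI
Why: double C-methylation of the acylphloroglucinol polyanion (the classical acylfilicinic acid preparation): the second methyl group enters the same, now more nucleophilic ring carbon and dearomatises the ring to a stable vinylogous acid, and limiting MeI curbs further methylation.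

Step 10
Reactants: 22 8-acetyl-5,7-dihydroxy-2,2-dimethyl-2H-chromene-6-carbaldehyde; 24 3,5-dihydroxy-4,4-dimethyl-2-propanoylcyclohexa-2,5-dien-1-one
Product: 26 2-[(8-acetyl-5,7-dihydroxy-2,2-dimethyl-2H-chromen-6-yl)methyl]-3,5-dihydroxy-4,4-dimethyl-6-propanoylcyclohexa-2,5-dien-1-one (target), via alkylidene trione 25 (not isolated)
Conditions: L-proline (20 mol%), Hantzsch ester (1.1 equiv), CH2Cl2, rt
Reagents that add atoms: none
Why: organocatalytic three-component reductive alkylation (Knoevenagel condensation, then conjugate hydride transfer from the Hantzsch ester): the only ring CH of 24 (C6) condenses with the proline-activated aldehyde and the dihydropyridine should reduce adduct 25 before a second molecule of 24 can add, under neutral conditions that spare the chromene and both acyl groups.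

**Compound list**

1 | phloroglucinol | Oc1cc(O)cc(O)c1 | starting material
2 | 3,5-bis(methoxymethoxy)phenol | COCOc1cc(O)cc(OCOC)c1 | intermediate
3 | 3,5-bis(methoxymethoxy)phenyl N-isopropylcarbamate | CC(C)NC(=O)Oc1cc(OCOC)cc(OCOC)c1 | intermediate
4 | 3,5-bis(methoxymethoxy)phenyl N-(tert-butyldimethylsilyl)-N-isopropylcarbamate (not isolated) | CC(C)N([Si](C)(C)C(C)(C)C)C(=O)Oc1cc(OCOC)cc(OCOC)c1 | intermediate
5 | 2-lithio-3,5-bis(methoxymethoxy)phenyl N-(tert-butyldimethylsilyl)-N-isopropylcarbamate (not isolated) | CC(C)N([Si](C)(C)C(C)(C)C)C(=O)Oc1cc(OCOC)cc(OCOC)c1[Li] | intermediate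
6 | 3,5-bis(methoxymethoxy)-2-(trimethylsilyl)phenyl N-(tert-butyldimethylsilyl)-N-isopropylcarbamate (not isolated) | CC(C)N([Si](C)(C)C(C)(C)C)C(=O)Oc1cc(OCOC)cc(OCOC)c1[Si](C)(C)C | intermediate
7 | 3,5-bis(methoxymethoxy)-2-(trimethylsilyl)phenyl N-isopropylcarbamate | CC(C)NC(=O)Oc1cc(OCOC)cc(OCOC)c1[Si](C)(C)C | intermediate
8 | 3,5-bis(methoxymethoxy)-2-(trimethylsilyl)phenol, present as its DBU-H phenoxide (not isolated) | COCOc1cc(O)c([Si](C)(C)C)c(OCOC)c1 | intermediate
9 | 3,5-bis(methoxymethoxy)-2-(trimethylsilyl)phenyl trifluoromethanesulfonate | COCOc1cc(OCOC)c([Si](C)(C)C)c(OS(=O)(=O)C(F)(F)F)c1 | intermediate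
10 | 3-methylbut-2-enal (prenal) | CC(C)=CC=O | starting material
11 | 3,5-bis(methoxymethoxy)benzyne (not isolated) | COCOC1=CC(OCOC)=CC#C1 | intermediate
12 | 3,5-bis(methoxymethoxy)-2-(2-methylprop-1-en-1-yl)-2H-benzo[b]oxete, racemic (not isolated) | COCOc1cc(OCOC)c2C(C=C(C)C)Oc2c1 | intermediate
13 | (6Z)-3,5-bis(methoxymethoxy)-6-(3-methylbut-2-en-1-ylidene)cyclohexa-2,4-dien-1-one (not isolated) | CC(C)=C/C=C1\C(=O)C=C(OCOC)C=C1OCOC | intermediate
14 | 5,7-bis(methoxymethoxy)-2,2-dimethyl-2H-chromene | COCOc1cc(OCOC)c2C=CC(C)(C)Oc2c1 | intermediate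
15 | 6-lithio-5,7-bis(methoxymethoxy)-2,2-dimethyl-2H-chromene (not isolated) | [Li]c1c(OCOC)cc2OC(C)(C)C=Cc2c1OCOC | intermediate
16 | lithium [5,7-bis(methoxymethoxy)-2,2-dimethyl-2H-chromen-6-yl](dimethylamino)methanolate, racemic (not isolated) | CN(C)C(O[Li])c1c(OCOC)cc2OC(C)(C)C=Cc2c1OCOC | intermediate
17 | 5,7-bis(methoxymethoxy)-2,2-dimethyl-2H-chromene-6-carbaldehyde | O=Cc1c(OCOC)cc2OC(C)(C)C=Cc2c1OCOC | intermediate
18 | lithium [5,7-bis(methoxymethoxy)-2,2-dimethyl-2H-chromen-6-yl](4-methylpiperazin-1-yl)methanolate, racemic (not isolated) | CN1CCN(CC1)C(O[Li])c1c(OCOC)cc2OC(C)(C)C=Cc2c1OCOC | intermediate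
19 | 8-lithio derivative of 18 (not isolated) | CN1CCN(CC1)C(O[Li])c1c(OCOC)c([Li])c2OC(C)(C)C=Cc2c1OCOC | intermediate
20 | dilithium bis-alkoxide from addition of 19 to N-methoxy-N-methylacetamide: C8 carries C(CH3)(OLi)N(OMe)Me, C6 carries CH(OLi)(4-methylpiperazin-1-yl) (not isolated) | CON(C)C(C)(O[Li])c1c(OCOC)c(C(O[Li])N2CCN(C)CC2)c(OCOC)c2C=CC(C)(C)Oc12 | intermediate
21 | 8-acetyl-5,7-bis(methoxymethoxy)-2,2-dimethyl-2H-chromene-6-carbaldehyde | CC(=O)c1c(OCOC)c(C=O)c(OCOC)c2C=CC(C)(C)Oc12 | intermediate
22 | 8-acetyl-5,7-dihydroxy-2,2-dimethyl-2H-chromene-6-carbaldehyde | CC(=O)c1c(O)c(C=O)c(O)c2C=CC(C)(C)Oc12 | intermediate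
23 | flopropione (2,4,6-trihydroxypropiophenone) | CCC(=O)c1c(O)cc(O)cc1O | starting material
24 | 3,5-dihydroxy-4,4-dimethyl-2-propanoylcyclohexa-2,5-dien-1-one (propionylfilicinic acid) | CCC(=O)C1=C(O)C(C)(C)C(O)=CC1=O | intermediate
25 | 2-[(8-acetyl-5,7-dihydroxy-2,2-dimethyl-2H-chromen-6-yl)methylidene]-5-hydroxy-4,4-dimethyl-6-propanoylcyclohex-5-ene-1,3-dione, alkene geometry undefined (not isolated) | CCC(=O)C1=C(O)C(C)(C)C(=O)C(=Cc2c(O)c3C=CC(C)(C)Oc3c(C(C)=O)c2O)C1=O | intermediate
26 | 2-[(8-acetyl-5,7-dihydroxy-2,2-dimethyl-2H-chromen-6-yl)methyl]-3,5-dihydroxy-4,4-dimethyl-6-propanoylcyclohexa-2,5-dien-1-one | CCC(=O)C1=C(O)C(C)(C)C(O)=C(Cc2c(O)c3c(c(C(C)=O)c2O)OC(C)(C)C=C3)C1=O | target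

**Step count**

Total: 10 steps. Longest linear sequence: 9 steps (steps 1 to 8 and step 10, from phloroglucinol); step 9 is a one-step branch.

**Steps most likely to fail**

Step 5. The aryne may be consumed by ene reaction with the allylic methyl groups of prenal or by fluoride-triggered self-condensation of the enal, and the quinone methide may be intercepted by a second aryne before it cyclises. The fallback builds the same pyran ring without an aryne. It sets out from 2, which is O-alkylated with 3-chloro-3-methylbut-1-yne (CuCl2·2H2O cat., DBU, MeCN, 0 °C) to give 1,3-bis(methoxymethoxy)-5-[(2-methylbut-3-yn-2-yl)oxy]benzene F1. Heating F1 in xylene at 140 °C should trigger the aryl propargyl ether Claisen rearrangement, 1,5-hydrogen shift and oxa-6π closure. Both ortho positions of F1 are equivalent, so a single chromene is expected, and the route is rejoined at 14.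

Step 7. Masking of the formyl group may be incomplete, so that butyl adds to the aldehyde. Metalation may stall at the hindered C8–H or stray to the vinylic C4–H. The aryllithium may also deprotonate the acetamide instead of accepting the acyl group. The fallback introduces the acetyl group last by electrophilic substitution. It sets out from 17, whose MOM ethers are removed (HCl, MeOH, 40 °C) to give 5,7-dihydroxy-2,2-dimethyl-2H-chromene-6-carbaldehyde F2. F2 is joined to 24 under the proline/Hantzsch ester conditions of step 10 to give 2-[(5,7-dihydroxy-2,2-dimethyl-2H-chromen-6-yl)methyl]-3,5-dihydroxy-4,4-dimethyl-6-propanoylcyclohexa-2,5-dien-1-one F3. Friedel–Crafts C-acetylation of F3 at C8, the only free ring position (acetic anhydride, BF3·OEt2, then K2CO3/MeOH to cleave any enol or phenol acetates and the boron chelate), should give 26, where the route is rejoined.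

Step 10. The Knoevenagel condensation may stall because the formyl group is locked in a hydrogen bond and conjugated with two phenolic oxygens, and the alkylidene intermediate may be captured by a second molecule of 24 or by a neighbouring phenol faster than hydride transfer. The fallback joins the halves before the phenols are unmasked, so that the electrophile is a non-chelated dialkoxybenzaldehyde with no free ortho hydroxyl. It sets out from 21, which is condensed and reduced with 24 (L-proline, Hantzsch ester, CH2Cl2) to give 2-{[8-acetyl-5,7-bis(methoxymethoxy)-2,2-dimethyl-2H-chromen-6-yl]methyl}-3,5-dihydroxy-4,4-dimethyl-6-propanoylcyclohexa-2,5-dien-1-one F4. Cleavage of the MOM ethers of F4 (HCl, MeOH, rt) should give 26, where the route is rejoined.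

**Further compounds**

F1 | step 5 | 1,3-bis(methoxymethoxy)-5-[(2-methylbut-3-yn-2-yl)oxy]benzene | COCOc1cc(OCOC)cc(OC(C)(C)C#C)c1
F2 | step 7 | 5,7-dihydroxy-2,2-dimethyl-2H-chromene-6-carbaldehyde | O=Cc1c(O)cc2OC(C)(C)C=Cc2c1O
F3 | step 7 | 2-[(5,7-dihydroxy-2,2-dimethyl-2H-chromen-6-yl)methyl]-3,5-dihydroxy-4,4-dimethyl-6-propanoylcyclohexa-2,5-dien-1-one | CCC(=O)C1=C(O)C(C)(C)C(O)=C(Cc2c(O)cc3OC(C)(C)C=Cc3c2O)C1=O
F4 | step 10 | 2-{[8-acetyl-5,7-bis(methoxymethoxy)-2,2-dimethyl-2H-chromen-6-yl]methyl}-3,5-dihydroxy-4,4-dimethyl-6-propanoylcyclohexa-2,5-dien-1-one | CCC(=O)C1=C(O)C(C)(C)C(O)=C(Cc2c(OCOC)c3C=CC(C)(C)Oc3c(C(C)=O)c2OCOC)C1=O
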